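## Retrosynthetic overview

1. The strategy rests on the one-carbon bridge C8 of the 2,7-dioxabicyclo[3.2.1]octan-3-one: its only bonds are to the acetal carbon C1, the bridgehead C5 and the quaternary C2 of the decalin, while the ester carbon, C6, C5, C4 and C3 form an unbranched 2-oxoglutarate chain.
2. The lactone ring (C1–O2) is closed last, by acetal exchange and lactonisation of a 2-methoxyoxolane; C5–H and C6–H come from reduction of the C5=C6 bond of a 2-methoxy-2,3-dihydrofuran and base equilibration at C6.
3. The oxolane ring (O7–C1) comes from Cloke–Wilson ring expansion of a methoxy/keto ester cyclopropane. The cyclopropane (C8–C1, C8–C5) comes from cobalt-porphyrin carbene transfer from the decalin carbaldehyde N-tosylhydrazone to the 3-methoxymethylidene derivative of dimethyl 2-oxoglutarate.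
4. Decalin aldehyde: ring B is cyclohexenone (rhodium-catalysed isopropenyl addition sets C4a; carbomethoxylation and axial methylation set C2). Ring A is built by radical addition of the isopropenyl group to acrolein and aldol condensation. The C1 methyl comes from methylenation and diimide reduction.
5. Ring order: ring B (purchased) → ring A → cyclopropane → oxolane → lactone.

Key step: step 13

Assumption: the antipode of the chiral cobalt porphyrin that gives the (8R) bridge carbon cannot be foretold for this alkene, so the ligand enantiomer is fixed by one trial with each antipode; locants C1–C8 are those of the 2,7-dioxabicyclo[3.2.1]octane, and decalin locants are those of the octahydronaphthalene.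

## Route

Step 1
Reactants: 1 cyclohex-2-en-1-one; 2 4,4,5,5-tetramethyl-2-(prop-1-en-2-yl)-1,3,2-dioxaborolane
Product: 3 (3R)-3-(prop-1-en-2-yl)cyclohexan-1-one
Conditions: [Rh(cod)Cl]2 (1.5 mol%), (R)-BINAP (3.5 mol%), KOH (0.2 equiv), 1,4-dioxane/H2O (10:1), 60 °C
Reagents that add atoms: none
Why: Rhodium-catalysed asymmetric conjugate addition of an alkenylboron reagent (Hayashi–Miyaura reaction) is reliable for cyclohexenone, the BINAP-bound alkenylrhodium adds to one enone face so that the future C4a is set by the ligand, and (R)-BINAP is expected to give the (R)-ketone by the sense known for aryl and alkenyl groups.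

Step 2
Reactants: 3 (3R)-3-(prop-1-en-2-yl)cyclohexan-1-one
Product: 4 methyl (4R)-2-oxo-4-(prop-1-en-2-yl)cyclohexane-1-carboxylate (keto and enol forms)
Conditions: NaH (2.2 equiv), (MeO)2CO (3 equiv), THF, reflux; then aq. HCl
Reagents that add atoms: dimethyl carbonate, COC(=O)OC
Why: Claisen-type C-acylation of the ketone under equilibrating conditions ends at the sodium enolate of the less hindered β-keto ester, at C6 of 3 and away from the isopropenyl-bearing carbon, and fixes no stereocentre.

Step 3
Reactants: 4 methyl (4R)-2-oxo-4-(prop-1-en-2-yl)cyclohexane-1-carboxylate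
Product: 5 methyl (1R,4R)-1-methyl-2-oxo-4-(prop-1-en-2-yl)cyclohexane-1-carboxylate
Conditions: K2CO3 (2 equiv), MeI (3 equiv), acetone, 50 °C
Reagents that add atoms: iodomethane, CI
Why: C-alkylation of the β-keto ester enolate, in which MeI enters axially through a chair-like transition state with the C4 isopropenyl group equatorial, so the new methyl ends cis to the isopropenyl group (1R) in the sense known for dihydrocarvone enolates, and any minor epimer is removed by chromatography.

Step 4
Reactants: 5 methyl (1R,4R)-1-methyl-2-oxo-4-(prop-1-en-2-yl)cyclohexane-1-carboxylate; 6 prop-2-enal (acrolein)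
Product: 7 methyl (1R,4R)-1-methyl-4-(2-methyl-5-oxopentan-2-yl)-2-oxocyclohexane-1-carboxylate
Conditions: Fe(acac)3 (30 mol%), PhSiH3 (2.5 equiv), 6 (3 equiv), EtOH/(CH2OH)2 (5:1), 60 °C
Reagents that add atoms: none
Why: Hydrogen-atom transfer from an iron hydride to the 1,1-disubstituted alkene gives the tertiary radical, which adds to acrolein in a Giese-type reductive olefin coupling and so builds the gem-dimethyl carbon C5 and the three-carbon arm of ring A without forming a stereocentre.

Step 5
Reactants: 7 methyl (1R,4R)-1-methyl-4-(2-methyl-5-oxopentan-2-yl)-2-oxocyclohexane-1-carboxylate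
Product: 9 methyl (2R,4aS)-2,5,5-trimethyl-1-oxo-1,2,3,4,4a,5,6,7-octahydronaphthalene-2-carboxylate, via aldol adduct 8 (not isolated)
Conditions: p-TsOH·H2O (10 mol%), PhMe, reflux, Dean–Stark trap
Reagents that add atoms: none
Why: Intramolecular aldol condensation in which the only enolisable ketone position (C3) attacks the aldehyde to close ring A (6-(enolexo)-exo-trig) and loss of water fixes the C8=C8a double bond in conjugation, whereas the aldol of the aldehyde enol onto the hindered ketone is reversible and cannot dehydrate at a bridgehead.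

Step 6
Reactants: 9 methyl (2R,4aS)-2,5,5-trimethyl-1-oxo-1,2,3,4,4a,5,6,7-octahydronaphthalene-2-carboxylate
Product: 10 methyl (2R,4aS)-2,5,5-trimethyl-1-methylidene-1,2,3,4,4a,5,6,7-octahydronaphthalene-2-carboxylate
Conditions: Ph3PCH3Br (2.5 equiv), KOtBu (2.3 equiv), PhMe, 80 °C
Reagents that add atoms: methyltriphenylphosphonium bromide, C[P+](c1ccccc1)(c1ccccc1)c1ccccc1.[Br-]
Why: Wittig methylenation with the unstabilised ylide adds 1,2 to the conjugated ketone, which has no α-hydrogen, and leaves the neopentyl ester alone; no stereocentre is formed.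

Step 7
Reactants: 10 methyl (2R,4aS)-2,5,5-trimethyl-1-methylidene-1,2,3,4,4a,5,6,7-octahydronaphthalene-2-carboxylate
Product: 11 methyl (1R,2R,4aS)-1,2,5,5-tetramethyl-1,2,3,4,4a,5,6,7-octahydronaphthalene-2-carboxylate
Conditions: 2-nitrobenzenesulfonohydrazide (10 equiv), Et3N (20 equiv), CH2Cl2, rt
Reagents that add atoms: none
Why: Diimide transfers H2 in a concerted syn fashion far faster to the 1,1-disubstituted exocyclic alkene than to the trisubstituted ring alkene, and it reaches C1 from the face opposite the axial C2 methyl (the only chair that the ring fusion allows has the ester equatorial), so the new methyl ends cis to the C2 methyl and C1 is set as (1R).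

Step 8
Reactants: 11 methyl (1R,2R,4aS)-1,2,5,5-tetramethyl-1,2,3,4,4a,5,6,7-octahydronaphthalene-2-carboxylate
Product: 12 [(1R,2R,4aS)-1,2,5,5-tetramethyl-1,2,3,4,4a,5,6,7-octahydronaphthalen-2-yl]methanol
Conditions: LiAlH4 (1.5 equiv), THF, 0 °C → rt; Fieser work-up
Reagents that add atoms: none
Why: Hydride reduction of the ester to the primary alcohol leaves the isolated alkene and all stereocentres untouched.

Step 9
Reactants: 12 [(1R,2R,4aS)-1,2,5,5-tetramethyl-1,2,3,4,4a,5,6,7-octahydronaphthalen-2-yl]methanol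
Product: 13 (1R,2R,4aS)-1,2,5,5-tetramethyl-1,2,3,4,4a,5,6,7-octahydronaphthalene-2-carbaldehyde
Conditions: Dess–Martin periodinane (1.3 equiv), CH2Cl2, rt
Reagents that add atoms: none
Why: Dess–Martin oxidation of the neopentyl alcohol gives the aldehyde, which has no α-hydrogen and cannot epimerise.

Step 10
Reactants: 13 (1R,2R,4aS)-1,2,5,5-tetramethyl-1,2,3,4,4a,5,6,7-octahydronaphthalene-2-carbaldehyde; 14 4-methylbenzenesulfonohydrazide
Product: 15 N'-[(E)-[(1R,2R,4aS)-1,2,5,5-tetramethyl-1,2,3,4,4a,5,6,7-octahydronaphthalen-2-yl]methylidene]-4-methylbenzenesulfonohydrazide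
Conditions: MeOH, 50 °C
Reagents that add atoms: none
Why: Condensation of the aldehyde with the sulfonyl hydrazide gives the (E)-N-tosylhydrazone and touches no stereocentre.

Step 11
Reactants: 16 methyl 4,4-dimethoxybutanoate
Product: 17 methyl (E)-4-methoxybut-3-enoate (E/Z mixture)
Conditions: TMSOTf (1.1 equiv), iPr2NEt (1.3 equiv), CH2Cl2, −20 °C → rt
Reagents that add atoms: none
Why: Gassman-type elimination in which TMSOTf ionises the dimethyl acetal and the amine removes the adjacent proton to give the enol ether, whose geometry is reset in step 12.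

Step 12
Reactants: 17 methyl (E)-4-methoxybut-3-enoate; 18 methyl chlorooxoacetate
Product: 20 dimethyl (3E)-3-(methoxymethylidene)-2-oxopentanedioate, via chloro ether adduct 19 (not isolated)
Conditions: pyridine (1.3 equiv), CH2Cl2, 0 °C → rt
Reagents that add atoms: none
Why: Acylation of an enol ether at its nucleophilic β-carbon by an oxalyl chloride half ester and loss of HCl is the standard route to 4-alkoxy-2-oxobut-3-enoates and gives the more stable (E)-isomer, and it is chosen over a condensation of dimethyl 2-oxoglutarate with an orthoformate because the C3 methylene of that ester is activated by one carbonyl group only.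

Step 13
Reactants: 15 N'-[(E)-[(1R,2R,4aS)-1,2,5,5-tetramethyl-1,2,3,4,4a,5,6,7-octahydronaphthalen-2-yl]methylidene]-4-methylbenzenesulfonohydrazide; 20 dimethyl (3E)-3-(methoxymethylidene)-2-oxopentanedioate
Product: 22 methyl 2-[(1R,2R,3S)-2-methoxy-1-(2-methoxy-2-oxoethyl)-3-[(1S,2R,4aS)-1,2,5,5-tetramethyl-1,2,3,4,4a,5,6,7-octahydronaphthalen-2-yl]cyclopropyl]-2-oxoacetate, via diazoalkane 21 (not isolated)
Conditions: [Co(P)] (5 mol%; P = 3,5-DitBu-ChenPhyrin, the D2-symmetric chiral amidoporphyrin, a divalent cobalt complex), Cs2CO3 (1.5 equiv), 20 (3 equiv), 1,4-dioxane, 60 °C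
Reagents that add atoms: none
Why: Cs2CO3 releases diazoalkane 21 from 15 (Bamford–Stevens), the divalent cobalt porphyrin takes it up with loss of N2 as a cobalt-bound carbene radical that has no β-hydrogen to shift because the neighbouring decalin carbon is quaternary, and this radical adds to the methoxy-bearing alkene carbon of 20 (future C1) to leave a radical at C5 that is stabilised by the keto ester. The C5 radical then displaces cobalt from the carbene carbon in a 3-exo-tet radical substitution, which closes the cyclopropane and completes the bonds C8–C1 and C8–C5. The closest known reaction is the cobalt-porphyrin metalloradical cyclopropanation of acrylates, vinyl ketones and other electron-poor alkenes with diazo compounds made in the flask from N-tosylhydrazones; a trisubstituted push–pull alkene and a tertiary-alkyl diazomethane lie at the edge of that scope. The carbene carbon (C8) is the only new stereocentre that is kept, and it is fixed by the chiral amide pocket of the porphyrin, which chooses the enantioface of the carbene radical, since the adjacent quaternary carbon alone gives little bias; the centres at C1 and C5 follow from the (E)-alkene and from the decalin avoiding the methoxy group, and both are erased in steps 14 and 17. The step needs carbene transfer to be faster than uncatalysed dipolar cycloaddition of 21 to the enone, than attack of 21 on the keto group and than hydrogen abstraction within the decalin, and this is secured by the slow release of 21, by the excess of 20 and by the radical-stabilising keto ester that directs the addition to C1.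

Step 14
Reactants: 22 methyl 2-[(1R,2R,3S)-2-methoxy-1-(2-methoxy-2-oxoethyl)-3-[(1S,2R,4aS)-1,2,5,5-tetramethyl-1,2,3,4,4a,5,6,7-octahydronaphthalen-2-yl]cyclopropyl]-2-oxoacetate
Product: 23 methyl (2S,3S)-2-methoxy-4-(2-methoxy-2-oxoethyl)-3-[(1S,2R,4aS)-1,2,5,5-tetramethyl-1,2,3,4,4a,5,6,7-octahydronaphthalen-2-yl]-2,3-dihydrofuran-5-carboxylate
Conditions: Sc(OTf)3 (2 mol%), CH2Cl2, −20 → 0 °C; Et3N quench
Reagents that add atoms: none
Why: Cloke–Wilson rearrangement in which the C1–C5 bond between the methoxy donor and the keto ester acceptor heterolyses and the enolate oxygen (O7) closes on the oxocarbenium carbon C1 to the five-membered 2-methoxy-2,3-dihydrofuran, with C8 untouched, the methoxy group expected trans to the decalin (a centre lost again in step 17), and protic acid avoided so that methanol is not eliminated to the furan.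

Step 15
Reactants: 23 methyl (2S,3S)-2-methoxy-4-(2-methoxy-2-oxoethyl)-3-[(1S,2R,4aS)-1,2,5,5-tetramethyl-1,2,3,4,4a,5,6,7-octahydronaphthalen-2-yl]-2,3-dihydrofuran-5-carboxylate
Product: 24 methyl (2S,3R,4R,5S)-5-methoxy-3-(2-methoxy-2-oxoethyl)-4-[(1S,2R,4aS)-1,2,5,5-tetramethyl-1,2,3,4,4a,5,6,7-octahydronaphthalen-2-yl]oxolane-2-carboxylate
Conditions: (IPr)CuCl (5 mol%; IPr = 1,3-bis(2,6-diisopropylphenyl)imidazol-2-ylidene), NaOtBu (5 mol%), (EtO)2MeSiH (3 equiv), tBuOH (3 equiv), PhMe, rt → 40 °C
Reagents that add atoms: none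
Why: Copper hydride conjugate reduction of the α,β-unsaturated ester, in which the ligated copper hydride delivers hydride to C5 from the face opposite the decalin on the neighbouring C8 (acetate arm cis to the decalin) and the copper enolate is protonated at C6 from the same open face to give mainly the 5,6-cis ester, whose C6 is corrected in step 16.

Step 16
Reactants: 24 methyl (2S,3R,4R,5S)-5-methoxy-3-(2-methoxy-2-oxoethyl)-4-[(1S,2R,4aS)-1,2,5,5-tetramethyl-1,2,3,4,4a,5,6,7-octahydronaphthalen-2-yl]oxolane-2-carboxylate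
Product: 25 methyl (2R,3R,4R,5S)-5-methoxy-3-(2-methoxy-2-oxoethyl)-4-[(1S,2R,4aS)-1,2,5,5-tetramethyl-1,2,3,4,4a,5,6,7-octahydronaphthalen-2-yl]oxolane-2-carboxylate
Conditions: NaOMe (0.3 equiv), MeOH, rt
Reagents that add atoms: none
Why: Epimerisation through the ester enolate places the C6 ester trans to the C5 acetate arm, the more stable arrangement on the oxolane, so C6 is set under thermodynamic control, and methoxide in methanol leaves the methyl esters and the acetal as they are.

Step 17
Reactants: 25 methyl (2R,3R,4R,5S)-5-methoxy-3-(2-methoxy-2-oxoethyl)-4-[(1S,2R,4aS)-1,2,5,5-tetramethyl-1,2,3,4,4a,5,6,7-octahydronaphthalen-2-yl]oxolane-2-carboxylate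
Product: 27 methyl (1S,5R,6R,8R)-3-oxo-8-[(1S,2R,4aS)-1,2,5,5-tetramethyl-1,2,3,4,4a,5,6,7-octahydronaphthalen-2-yl]-2,7-dioxabicyclo[3.2.1]octane-6-carboxylate, via lactol 26 (not isolated)
Conditions: 1 M aq. HCl/THF (1:4), rt; then PPTS (10 mol%), PhMe, 80 °C
Reagents that add atoms: water, O
Why: Acid hydrolysis of the methyl acetal gives the lactol, whose anomeric hydroxyl attacks the arm ester in an acid-catalysed lactonisation that closes the six-membered lactone of the bicycle, and C1 is set by the bridge itself because only the anomer with the hydroxyl on the face of the C5 arm can lactonise while the anomers interconvert.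

## Compound list

1 | cyclohex-2-en-1-one | O=C1C=CCCC1 | starting material
2 | 4,4,5,5-tetramethyl-2-(prop-1-en-2-yl)-1,3,2-dioxaborolane | CC(=C)B1OC(C)(C)C(C)(C)O1 | starting material
3 | (3R)-3-(prop-1-en-2-yl)cyclohexan-1-one | O=C1C[C@H](C(C)=C)CCC1 | intermediate
4 | methyl (4R)-2-oxo-4-(prop-1-en-2-yl)cyclohexane-1-carboxylate | COC(=O)C1CC[C@@H](C(C)=C)CC1=O | intermediate
5 | methyl (1R,4R)-1-methyl-2-oxo-4-(prop-1-en-2-yl)cyclohexane-1-carboxylate | COC(=O)[C@]1(C)CC[C@@H](C(C)=C)CC1=O | intermediate
6 | prop-2-enal (acrolein) | C=CC=O | starting material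
7 | methyl (1R,4R)-1-methyl-4-(2-methyl-5-oxopentan-2-yl)-2-oxocyclohexane-1-carboxylate | COC(=O)[C@]1(C)CC[C@@H](C(C)(C)CCC=O)CC1=O | intermediate
8 | methyl (2R,4aR)-8-hydroxy-2,5,5-trimethyl-1-oxodecahydronaphthalene-2-carboxylate (aldol adduct, C8 and C8a epimers) | COC(=O)[C@]1(C)CC[C@@H]2C(C(O)CCC2(C)C)C1=O | intermediate
9 | methyl (2R,4aS)-2,5,5-trimethyl-1-oxo-1,2,3,4,4a,5,6,7-octahydronaphthalene-2-carboxylate | COC(=O)[C@]1(C)CC[C@@H]2C(=CCCC2(C)C)C1=O | intermediate
10 | methyl (2R,4aS)-2,5,5-trimethyl-1-methylidene-1,2,3,4,4a,5,6,7-octahydronaphthalene-2-carboxylate | COC(=O)[C@]1(C)CC[C@@H]2C(=CCCC2(C)C)C1=C | intermediate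
11 | methyl (1R,2R,4aS)-1,2,5,5-tetramethyl-1,2,3,4,4a,5,6,7-octahydronaphthalene-2-carboxylate | COC(=O)[C@]1(C)CC[C@@H]2C(=CCCC2(C)C)[C@H]1C | intermediate
12 | [(1R,2R,4aS)-1,2,5,5-tetramethyl-1,2,3,4,4a,5,6,7-octahydronaphthalen-2-yl]methanol | OC[C@]1(C)CC[C@@H]2C(=CCCC2(C)C)[C@H]1C | intermediate
13 | (1R,2R,4aS)-1,2,5,5-tetramethyl-1,2,3,4,4a,5,6,7-octahydronaphthalene-2-carbaldehyde | O=C[C@]1(C)CC[C@@H]2C(=CCCC2(C)C)[C@H]1C | intermediate
14 | 4-methylbenzenesulfonohydrazide | Cc1ccc(cc1)S(=O)(=O)NN | starting material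
15 | N'-[(E)-[(1R,2R,4aS)-1,2,5,5-tetramethyl-1,2,3,4,4a,5,6,7-octahydronaphthalen-2-yl]methylidene]-4-methylbenzenesulfonohydrazide | Cc1ccc(cc1)S(=O)(=O)N/N=C/[C@]1(C)CC[C@@H]2C(=CCCC2(C)C)[C@H]1C | intermediate
16 | methyl 4,4-dimethoxybutanoate | COC(OC)CCC(=O)OC | starting material
17 | methyl (E)-4-methoxybut-3-enoate | CO/C=C/CC(=O)OC | intermediate
18 | methyl chlorooxoacetate | COC(=O)C(Cl)=O | starting material
19 | dimethyl 3-[chloro(methoxy)methyl]-2-oxopentanedioate (chloro ether adduct) | COC(Cl)C(C(=O)C(=O)OC)CC(=O)OC | intermediate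
20 | dimethyl (3E)-3-(methoxymethylidene)-2-oxopentanedioate | CO/C=C(/C(=O)C(=O)OC)CC(=O)OC | intermediate
21 | (1R,2R,4aS)-2-(diazomethyl)-1,2,5,5-tetramethyl-1,2,3,4,4a,5,6,7-octahydronaphthalene | [N-]=[N+]=C[C@]1(C)CC[C@@H]2C(=CCCC2(C)C)[C@H]1C | intermediate
22 | methyl 2-[(1R,2R,3S)-2-methoxy-1-(2-methoxy-2-oxoethyl)-3-[(1S,2R,4aS)-1,2,5,5-tetramethyl-1,2,3,4,4a,5,6,7-octahydronaphthalen-2-yl]cyclopropyl]-2-oxoacetate | CO[C@H]1[C@](CC(=O)OC)(C(=O)C(=O)OC)[C@@H]1[C@]1(C)CC[C@@H]2C(=CCCC2(C)C)[C@H]1C | intermediate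
23 | methyl (2S,3S)-2-methoxy-4-(2-methoxy-2-oxoethyl)-3-[(1S,2R,4aS)-1,2,5,5-tetramethyl-1,2,3,4,4a,5,6,7-octahydronaphthalen-2-yl]-2,3-dihydrofuran-5-carboxylate | CO[C@H]1OC(C(=O)OC)=C(CC(=O)OC)[C@@H]1[C@]1(C)CC[C@@H]2C(=CCCC2(C)C)[C@H]1C | intermediate
24 | methyl (2S,3R,4R,5S)-5-methoxy-3-(2-methoxy-2-oxoethyl)-4-[(1S,2R,4aS)-1,2,5,5-tetramethyl-1,2,3,4,4a,5,6,7-octahydronaphthalen-2-yl]oxolane-2-carboxylate | COC(=O)[C@H]1O[C@H](OC)[C@@H]([C@]2(C)CC[C@@H]3C(=CCCC3(C)C)[C@H]2C)[C@H]1CC(=O)OC | intermediate
25 | methyl (2R,3R,4R,5S)-5-methoxy-3-(2-methoxy-2-oxoethyl)-4-[(1S,2R,4aS)-1,2,5,5-tetramethyl-1,2,3,4,4a,5,6,7-octahydronaphthalen-2-yl]oxolane-2-carboxylate | COC(=O)[C@@H]1O[C@H](OC)[C@@H]([C@]2(C)CC[C@@H]3C(=CCCC3(C)C)[C@H]2C)[C@H]1CC(=O)OC | intermediate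
26 | methyl (2R,3R,4R)-5-hydroxy-3-(2-methoxy-2-oxoethyl)-4-[(1S,2R,4aS)-1,2,5,5-tetramethyl-1,2,3,4,4a,5,6,7-octahydronaphthalen-2-yl]oxolane-2-carboxylate (lactol, both anomers) | COC(=O)[C@@H]1OC(O)[C@@H]([C@]2(C)CC[C@@H]3C(=CCCC3(C)C)[C@H]2C)[C@H]1CC(=O)OC | intermediate
27 | methyl (1S,5R,6R,8R)-3-oxo-8-[(1S,2R,4aS)-1,2,5,5-tetramethyl-1,2,3,4,4a,5,6,7-octahydronaphthalen-2-yl]-2,7-dioxabicyclo[3.2.1]octane-6-carboxylate | COC(=O)[C@@H]1O[C@H]2OC(=O)C[C@@H]1[C@@H]2[C@]1(C)CC[C@@H]2C(=CCCC2(C)C)[C@H]1C | target

## Step count and risks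

Total: 17 steps (10 to hydrazone 15, 2 to alkene 20, 5 from their union). Longest linear sequence: 15 steps (steps 1–10 and 13–17).

**Step 13.** Carbene transfer to the hindered trisubstituted push–pull alkene may be slower than uncatalysed dipolar cycloaddition or hydrogen abstraction inside the decalin, and the catalyst may give poor enantiofacial control at C8. Fallback, setting out from 15: deprotonation with NaH and warming of the dry sodium salt with 20 in PhMe at 80 °C, in the dark and without metal, lets diazoalkane 21 add to the enone in a 1,3-dipolar cycloaddition (diazo carbon to the methoxy-bearing carbon) to give the 1-pyrazoline adduct F1. Irradiation at 350 nm extrudes N2 and closes the ring, and the route is rejoined at 22. Without the catalyst only the decalin controls the carbene carbon, so the epimer is separated at 22 or 23.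

**Step 15.** Hydride transfer to the tetrasubstituted, oxygen-bearing C5=C6 bond may be too slow, leaving the dihydrofuran unreduced. Fallback, setting out from 23: LiOH in THF/H2O hydrolyses both methyl esters to the dihydrofuran diacid F2. As its bis(triethylammonium) salt this is hydrogenated with the matched enantiomer of Ru(OAc)2(BINAP) (H2, 50 bar, MeOH, 40 °C). This carboxylate-directed hydrogenation of an α-alkoxy acrylic acid leaves the isolated trisubstituted alkene alone and adds H2 to the face away from the decalin, giving the 5,6-cis oxolane diacid F3. TMSCHN2 (PhMe/MeOH) restores the dimethyl ester and the route is rejoined at 24.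

**Step 7.** Diimide may fail to distinguish the two alkenes of the diene, or may give poor facial selectivity at C1. Fallback, setting out from 9: MeLi/CeCl3 (THF, −78 °C) adds to the ketone to give the tertiary allylic alcohol F4. Pyridinium chlorochromate (CH2Cl2) transposes it oxidatively (Babler–Dauben) to the enone F5, with the carbonyl at C8 and the methyl-bearing C1 in the double bond. Li/NH3 (THF, −78 °C) followed by PhNTf2 reduces the enone with axial protonation at C1 on the face of H-4a and traps the C8 enolate as the enol triflate F6. Pd(OAc)2, PPh3, Bu3N and HCO2H (DMF, 60 °C) replace the triflate by hydrogen, and the route is rejoined at 11.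

## Further compounds

F1 | step 13 | methyl 2-[4-methoxy-3-(2-methoxy-2-oxoethyl)-5-(1,2,5,5-tetramethyl-1,2,3,4,4a,5,6,7-octahydronaphthalen-2-yl)-4,5-dihydro-3H-pyrazol-3-yl]-2-oxoacetate (1-pyrazoline adduct) | CO[C@H]1[C@](CC(=O)OC)(C(=O)C(=O)OC)N=N[C@@H]1[C@]1(C)CC[C@@H]2C(=CCCC2(C)C)[C@H]1C
F2 | step 15 | (2S,3S)-4-(carboxymethyl)-2-methoxy-3-(1,2,5,5-tetramethyl-1,2,3,4,4a,5,6,7-octahydronaphthalen-2-yl)-2,3-dihydrofuran-5-carboxylic acid (dihydrofuran diacid) | CO[C@H]1OC(C(O)=O)=C(CC(O)=O)[C@@H]1[C@]1(C)CC[C@@H]2C(=CCCC2(C)C)[C@H]1C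
F3 | step 15 | (2S,3R,4R,5S)-3-(carboxymethyl)-5-methoxy-4-(1,2,5,5-tetramethyl-1,2,3,4,4a,5,6,7-octahydronaphthalen-2-yl)oxolane-2-carboxylic acid (5,6-cis oxolane diacid) | OC(=O)[C@H]1O[C@H](OC)[C@@H]([C@]2(C)CC[C@@H]3C(=CCCC3(C)C)[C@H]2C)[C@H]1CC(O)=O
F4 | step 7 | methyl (2R,4aS)-1-hydroxy-1,2,5,5-tetramethyl-1,2,3,4,4a,5,6,7-octahydronaphthalene-2-carboxylate (tertiary allylic alcohol, C1 epimers) | COC(=O)[C@]1(C)CC[C@@H]2C(=CCCC2(C)C)C1(C)O
F5 | step 7 | methyl (2R,4aS)-1,2,5,5-tetramethyl-8-oxo-2,3,4,4a,5,6,7,8-octahydronaphthalene-2-carboxylate (transposed enone) | COC(=O)[C@]1(C)CC[C@@H]2C(C(=O)CCC2(C)C)=C1C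
F6 | step 7 | methyl (1R,2R,4aS)-1,2,5,5-tetramethyl-8-(trifluoromethylsulfonyloxy)-1,2,3,4,4a,5,6,7-octahydronaphthalene-2-carboxylate (enol triflate) | COC(=O)[C@]1(C)CC[C@@H]2C(=C(OS(=O)(=O)C(F)(F)F)CCC2(C)C)[C@H]1C
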